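**Retrosynthetic overview**

1. Enabling feature: in quinone ring B (C1′ on chroman C3, C3′ and C6′ the carbonyl carbons, C4′ the hydroxyl carbon, C5′ the prenyl carbon) the array C4′(OH)=C5′(prenyl)–C6′=O is an enolised 2-prenyl-1,3-dicarbonyl. C4′ is therefore an acyl carbon and C5′ the α-carbon of the C6′ ketone, so the C4′–C5′ bond is a Claisen (Dieckmann-type) retron.
2. 23 ⇒ 22: the C3′ oxygen is added last, by oxidation of a ring B resorcinol at its only free position para to a hydroxyl.
3. 22 ⇒ 18 (key step, one pot): ring B is opened at C4′–C5′ to a 5-oxo-2-enoate; the O1–C2 bond of ring C and the C1′–H go back to a 2-acyl-γ-butyrolactone. This temporary ring activates C1′ with its carbonyl, which leaves as CO2 when the ring A phenoxide closes ring C.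
4. 18 ⇒ lactone 12 + 5-methylhex-4-enoic acid 13 (C5′, C6′ and the prenyl group) + methyl propiolate 16 (C2′ to C4′); 12 ⇒ aldehyde 6 + dimethyl succinate 7 (Stobbe condensation, asymmetric hydrogenation sets C3, ester reduction).
5. 6 ⇒ 2,4,6-trihydroxybenzaldehyde 1 (prenyl placed by aromatic Claisen rearrangement). Ring order: A (bought), temporary lactone, then C and B, in that order, in the key step.

Key step: step 11

Remark: prenyl = 3-methylbut-2-en-1-yl and locants follow the isoflavan skeleton; tert-butyl (2-methylbut-3-en-2-yl) carbonate and 5-methylhex-4-enoic acid are taken as purchasable, and the (S,S) ligand of step 6 is assumed, by analogy with simpler β-aryl itaconate half-esters, to give the (R) acid (otherwise the antipodal ligand is used).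

**Route**

Step 1
Reactants: 1 2,4,6-trihydroxybenzaldehyde
Product: 2 2-hydroxy-4,6-bis(methoxymethoxy)benzaldehyde
Conditions: MOMCl (2.2 equiv), iPr2NEt, CH2Cl2, 0 °C → rt
Reagents that add atoms: chloromethyl methyl ether (MOMCl), COCCl
Why: O-alkylation (acetal protection) of the para hydroxyl and one ortho hydroxyl; the remaining ortho hydroxyl is deactivated by its hydrogen bond to the formyl oxygen and stays free.

Step 2
Reactants: 2 2-hydroxy-4,6-bis(methoxymethoxy)benzaldehyde
Product: 3 2,4-bis(methoxymethoxy)-6-[(2-methylbut-3-en-2-yl)oxy]benzaldehyde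
Conditions: tert-butyl (2-methylbut-3-en-2-yl) carbonate (1.5 equiv), Pd(PPh3)4 (2 mol %), THF, 0 °C → rt
Reagents that add atoms: tert-butyl (2-methylbut-3-en-2-yl) carbonate, CC(C)(C)OC(=O)OC(C)(C)C=C
Why: Tsuji–Trost O-allylation, in which the phenoxide attacks the 1,1-dimethylallyl palladium complex at its substituted terminus and gives the tertiary allyl aryl ether.

Step 3
Reactants: 3 2,4-bis(methoxymethoxy)-6-[(2-methylbut-3-en-2-yl)oxy]benzaldehyde
Product: 5 2-hydroxy-4,6-bis(methoxymethoxy)-3-prenylbenzaldehyde, via ortho-dienone 4 (not isolated)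
Conditions: toluene, 110 °C
Reagents that add atoms: none
Why: aromatic Claisen rearrangement ([3,3]-sigmatropic) to the only free ortho position turns the tertiary ether into a prenyl group on the carbon between two oxygens, and enolisation of the dienone restores the arene.

Step 4
Reactants: 5 2-hydroxy-4,6-bis(methoxymethoxy)-3-prenylbenzaldehyde
Product: 6 2-methoxy-4,6-bis(methoxymethoxy)-3-prenylbenzaldehyde
Conditions: MeI, K2CO3, DMF, 40 °C
Reagents that add atoms: iodomethane, CI
Why: Williamson ether synthesis on the last free phenol fixes the methoxy group between the formyl carbon and the prenyl group (C5 of the target).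

Step 5
Reactants: 6 2-methoxy-4,6-bis(methoxymethoxy)-3-prenylbenzaldehyde; 7 dimethyl succinate
Product: 9 (3E)-3-(methoxycarbonyl)-4-[2-methoxy-4,6-bis(methoxymethoxy)-3-prenylphenyl]but-3-enoic acid, via paraconic ester 8 (not isolated)
Conditions: NaOMe (1.5 equiv), MeOH, reflux; then cold 1 M HCl to pH 3
Reagents that add atoms: none
Why: Stobbe condensation, in which aldol addition, lactonisation and E1cB ring opening give the alkylidene succinic half-ester with the aryl group trans to the ester and the free acid on the CH2 arm.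

Step 6
Reactants: 9 (3E)-3-(methoxycarbonyl)-4-[2-methoxy-4,6-bis(methoxymethoxy)-3-prenylphenyl]but-3-enoic acid
Product: 10 (3R)-3-(methoxycarbonyl)-4-[2-methoxy-4,6-bis(methoxymethoxy)-3-prenylphenyl]butanoic acid
Conditions: H2 (5 bar), [Rh(cod)((S,S)-Et-DuPhos)]BF4 (1 mol %), NaOMe (10 mol %), MeOH, 25 °C
Reagents that add atoms: none
Why: asymmetric hydrogenation of an itaconate-type half-ester, in which the carboxylate-bound alkene takes up H2 on the face selected by the chiral bisphospholane and so sets C3 as (R), while the isolated trisubstituted alkene does not bind to the cationic rhodium centre and is expected to stay.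

Step 7
Reactants: 10 (3R)-3-(methoxycarbonyl)-4-[2-methoxy-4,6-bis(methoxymethoxy)-3-prenylphenyl]butanoic acid
Product: 12 (4R)-4-{[2-methoxy-4,6-bis(methoxymethoxy)-3-prenylphenyl]methyl}oxolan-2-one, via hydroxy acid 11 (not isolated)
Conditions: LiOH (1.0 equiv), THF–H2O, then evaporation; LiBH4 (2 equiv), THF, 0 °C → rt; AcOH, 40 °C
Reagents that add atoms: none
Why: chemoselective borohydride reduction of the ester beside the lithium carboxylate, then acid-promoted lactonisation, should give the β-substituted γ-butyrolactone without epimerising the stereocentre.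

Step 8
Reactants: 12 (4R)-4-{[2-methoxy-4,6-bis(methoxymethoxy)-3-prenylphenyl]methyl}oxolan-2-one; 13 5-methylhex-4-enoic acid
Product: 15 (4R)-4-{[2-methoxy-4,6-bis(methoxymethoxy)-3-prenylphenyl]methyl}-3-(5-methylhex-4-enoyl)oxolan-2-one, via acyl imidazole 14 (not isolated)
Conditions: 13, CDI, THF, rt; then added to 12 and LiN(SiMe3)2 (3.2 equiv), THF, −78 → −20 °C; AcOH
Reagents that add atoms: none
Why: crossed Claisen C-acylation of the lactone lithium enolate, whose only enolisable carbon is C1′, by the acyl imidazole; the new centre at C1′ stays enolisable and its configuration is of no consequence.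

Step 9
Reactants: 15 (4R)-4-{[2-methoxy-4,6-bis(methoxymethoxy)-3-prenylphenyl]methyl}-3-(5-methylhex-4-enoyl)oxolan-2-one; 16 methyl propiolate
Product: 17 methyl (2E)-3-[(4R)-4-{[2-methoxy-4,6-bis(methoxymethoxy)-3-prenylphenyl]methyl}-3-(5-methylhex-4-enoyl)-2-oxooxolan-3-yl]prop-2-enoate
Conditions: 16 (1.3 equiv), DABCO (10 mol %), CH2Cl2, 0 °C → rt
Reagents that add atoms: none
Why: amine-catalysed Michael addition of the 2-acyl lactone, the most acidic C–H of 15, to the ynoate makes C1′ quaternary and brings in C2′ to C4′; either epimer at C1′ and either alkene geometry serves, because both are erased in step 11.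

Step 10
Reactants: 17 methyl (2E)-3-[(4R)-4-{[2-methoxy-4,6-bis(methoxymethoxy)-3-prenylphenyl]methyl}-3-(5-methylhex-4-enoyl)-2-oxooxolan-3-yl]prop-2-enoate
Product: 18 methyl (2E)-3-[(4R)-4-{[4,6-dihydroxy-2-methoxy-3-prenylphenyl]methyl}-3-(5-methylhex-4-enoyl)-2-oxooxolan-3-yl]prop-2-enoate
Conditions: HCl (1.25 M in MeOH), 0 °C → rt
Reagents that add atoms: none
Why: acid-catalysed acetal exchange removes both MOM groups as dimethoxymethane under conditions that should be too mild to add to the trisubstituted alkenes or to open the lactone.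

Step 11
Reactants: 18 methyl (2E)-3-[(4R)-4-{[4,6-dihydroxy-2-methoxy-3-prenylphenyl]methyl}-3-(5-methylhex-4-enoyl)-2-oxooxolan-3-yl]prop-2-enoate
Product: 22 4-[(3R)-7-hydroxy-5-methoxy-6-prenylchroman-3-yl]-2-prenylbenzene-1,3-diol, via chroman keto acid 19 (not isolated), via keto enoate 20 (not isolated), via enedione 21 (not isolated)
Conditions: Cs2CO3 (3 equiv), DMF, argon, 90 °C; then NaOMe (5 equiv), MeOH, 60 °C; AcOH
Reagents that add atoms: none
Why: Proposed new method: the C8a phenoxide of ring A attacks C2 of the 2-acyl-γ-butyrolactone in a 6-exo-tet alkyl–oxygen cleavage that closes ring C, the β-keto carboxylate 19 set free loses CO2, and the resulting dienolate is protonated to 20; under methoxide the C5′ enolate of the C6′ ketone then attacks the C4′ ester in a 6-(enolendo)-exo-trig Claisen (Dieckmann-type) condensation that forms the C4′–C5′ bond and closes ring B, and the enedione 21 tautomerises to the resorcinol 22. The closest known reaction types are the decarboxylative opening of 2-acyl-γ-butyrolactones at the alkyl carbon by halide or thiolate (a Krapcho-type dealkoxycarbonylation) and the alkoxide-mediated cyclisation of 5-oxo esters to cyclohexane-1,3-diones; what is new is the internal phenoxide in the first event and the one-pot union of the two. No stereocentre is formed: C3 keeps its configuration because none of its bonds is broken and it is not α to a carbonyl in 18 to 22, and the centre at C1′ and the alkene geometry vanish in the arene. The step needs C-acylation at C5′ in preference to O-acylation or reaction at C1′: only C5′ can close a six-membered carbocycle, enol lactone formation is reversible under methoxide, and aromatisation to the resorcinolate makes the C-acylation irreversible. It also needs the quaternary β-keto lactone to survive until ring C is closed, which is why non-nucleophilic carbonate is used first and methoxide only after the decarboxylation; the E/Z geometry of the enoate does not matter because the dienolate of 20 equilibrates it.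

Step 12
Reactants: 22 4-[(3R)-7-hydroxy-5-methoxy-6-prenylchroman-3-yl]-2-prenylbenzene-1,3-diol
Product: 23 2-hydroxy-5-[(3R)-7-hydroxy-5-methoxy-6-prenylchroman-3-yl]-3-prenylcyclohexa-2,5-diene-1,4-dione
Conditions: K2[ON(SO3)2] (2.2 equiv), KH2PO4 buffer (pH 6), acetone–H2O, 0 °C
Reagents that add atoms: potassium nitrosodisulfonate (Fremy's salt), [K+].[K+].[O]N(S(=O)(=O)[O-])S(=O)(=O)[O-]
Why: Teuber oxidation, in which the nitroxyl radical oxidises the resorcinol ring at C3′, its only free position para to a hydroxyl, to the p-quinone and leaves the C4′ hydroxyl, whereas the ring A phenol has no free para position.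

**Compound list**

1 | 2,4,6-trihydroxybenzaldehyde | O=Cc1c(O)cc(O)cc1O | starting material
2 | 2-hydroxy-4,6-bis(methoxymethoxy)benzaldehyde | O=Cc1c(O)cc(OCOC)cc1OCOC | intermediate
3 | 2,4-bis(methoxymethoxy)-6-[(2-methylbut-3-en-2-yl)oxy]benzaldehyde | O=Cc1c(OC(C)(C)C=C)cc(OCOC)cc1OCOC | intermediate
4 | 2,4-bis(methoxymethoxy)-6-oxo-5-prenylcyclohexa-1,3-diene-1-carbaldehyde (ortho-dienone, racemic, not isolated) | O=CC1=C(OCOC)C=C(OCOC)C(CC=C(C)C)C1=O | intermediate
5 | 2-hydroxy-4,6-bis(methoxymethoxy)-3-prenylbenzaldehyde | O=Cc1c(O)c(CC=C(C)C)c(OCOC)cc1OCOC | intermediate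
6 | 2-methoxy-4,6-bis(methoxymethoxy)-3-prenylbenzaldehyde | O=Cc1c(OC)c(CC=C(C)C)c(OCOC)cc1OCOC | intermediate
7 | dimethyl succinate | COC(=O)CCC(=O)OC | starting material
8 | methyl 2-[2-methoxy-4,6-bis(methoxymethoxy)-3-prenylphenyl]-5-oxooxolane-3-carboxylate (paraconic ester, mixture of stereoisomers, not isolated) | COC(=O)C1CC(=O)OC1c1c(OC)c(CC=C(C)C)c(OCOC)cc1OCOC | intermediate
9 | (3E)-3-(methoxycarbonyl)-4-[2-methoxy-4,6-bis(methoxymethoxy)-3-prenylphenyl]but-3-enoic acid | COC(=O)/C(CC(=O)O)=C/c1c(OC)c(CC=C(C)C)c(OCOC)cc1OCOC | intermediate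
10 | (3R)-3-(methoxycarbonyl)-4-[2-methoxy-4,6-bis(methoxymethoxy)-3-prenylphenyl]butanoic acid | COC(=O)[C@@H](CC(=O)O)Cc1c(OC)c(CC=C(C)C)c(OCOC)cc1OCOC | intermediate
11 | (3R)-3-(hydroxymethyl)-4-[2-methoxy-4,6-bis(methoxymethoxy)-3-prenylphenyl]butanoic acid (formed as its lithium salt, not isolated) | OC[C@@H](CC(=O)O)Cc1c(OC)c(CC=C(C)C)c(OCOC)cc1OCOC | intermediate
12 | (4R)-4-{[2-methoxy-4,6-bis(methoxymethoxy)-3-prenylphenyl]methyl}oxolan-2-one | O=C1C[C@@H](Cc2c(OC)c(CC=C(C)C)c(OCOC)cc2OCOC)CO1 | intermediate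
13 | 5-methylhex-4-enoic acid | CC(C)=CCCC(=O)O | starting material
14 | 1-(1H-imidazol-1-yl)-5-methylhex-4-en-1-one (acyl imidazole, not isolated) | CC(C)=CCCC(=O)n1ccnc1 | intermediate
15 | (4R)-4-{[2-methoxy-4,6-bis(methoxymethoxy)-3-prenylphenyl]methyl}-3-(5-methylhex-4-enoyl)oxolan-2-one (C3 of the lactone enolisable, both epimers) | O=C1C(C(=O)CCC=C(C)C)[C@@H](Cc2c(OC)c(CC=C(C)C)c(OCOC)cc2OCOC)CO1 | intermediate
16 | methyl propiolate | C#CC(=O)OC | starting material
17 | methyl (2E)-3-[(4R)-4-{[2-methoxy-4,6-bis(methoxymethoxy)-3-prenylphenyl]methyl}-3-(5-methylhex-4-enoyl)-2-oxooxolan-3-yl]prop-2-enoate (both epimers at the quaternary carbon) | O=C1C(C(=O)CCC=C(C)C)(/C=C/C(=O)OC)[C@@H](Cc2c(OC)c(CC=C(C)C)c(OCOC)cc2OCOC)CO1 | intermediate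
18 | methyl (2E)-3-[(4R)-4-{[4,6-dihydroxy-2-methoxy-3-prenylphenyl]methyl}-3-(5-methylhex-4-enoyl)-2-oxooxolan-3-yl]prop-2-enoate (both epimers at the quaternary carbon) | O=C1C(C(=O)CCC=C(C)C)(/C=C/C(=O)OC)[C@@H](Cc2c(OC)c(CC=C(C)C)c(O)cc2O)CO1 | intermediate
19 | 2-[(3R)-7-hydroxy-5-methoxy-6-prenylchroman-3-yl]-2-[(1E)-3-methoxy-3-oxoprop-1-en-1-yl]-7-methyl-3-oxooct-6-enoic acid (formed as its caesium salt, not isolated) | COc1c(CC=C(C)C)c(O)cc2c1C[C@H](C(C(=O)O)(C(=O)CCC=C(C)C)/C=C/C(=O)OC)CO2 | intermediate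
20 | methyl (2E)-4-[(3R)-7-hydroxy-5-methoxy-6-prenylchroman-3-yl]-9-methyl-5-oxodeca-2,8-dienoate (C4 epimers, not isolated) | COc1c(CC=C(C)C)c(O)cc2c1C[C@H](C(C(=O)CCC=C(C)C)/C=C/C(=O)OC)CO2 | intermediate
21 | 6-[(3R)-7-hydroxy-5-methoxy-6-prenylchroman-3-yl]-2-prenylcyclohex-4-ene-1,3-dione (not isolated) | COc1c(CC=C(C)C)c(O)cc2c1C[C@H](C1C=CC(=O)C(CC=C(C)C)C1=O)CO2 | intermediate
22 | 4-[(3R)-7-hydroxy-5-methoxy-6-prenylchroman-3-yl]-2-prenylbenzene-1,3-diol | COc1c(CC=C(C)C)c(O)cc2c1C[C@H](c1ccc(O)c(CC=C(C)C)c1O)CO2 | intermediate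
23 | 2-hydroxy-5-[(3R)-7-hydroxy-5-methoxy-6-prenylchroman-3-yl]-3-prenylcyclohexa-2,5-diene-1,4-dione | COc1c(CC=C(C)C)c(O)cc2c1C[C@H](C1=CC(=O)C(O)=C(CC=C(C)C)C1=O)CO2 | target

**Step count and risks**

Total step count: 12. Longest linear sequence: 12 steps (1 to 23).

Steps most likely to fail:

1. Step 11 (proposed new method). Alkyl–oxygen cleavage of the lactone by the phenoxide may be too slow, so that acyl transfer to the phenoxide or loss of the acyl group from the quaternary β-keto lactone takes over before ring C closes.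
 Fallback, known chemistry throughout, setting out from 12 and coming back at 20: ring C is closed by a Williamson etherification before C1′ is activated, and an allyl ester replaces the lactone as the removable activating group.
 - The lactone 12 is saponified with LiOH (1 equiv) and the carboxylate alkylated with allyl bromide in DMF to the hydroxy allyl ester F1.
 - MsCl and Et3N give the mesylate F2, and aqueous HCl in THF removes both MOM groups to give the diphenol mesylate F3.
 - K2CO3 in DMF closes ring C (6-exo-tet displacement by the ortho phenoxide) and allyl bromide added to the same pot caps the remaining phenol, giving the allyl chromanylacetate F4.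
 - LiN(SiMe3)2 and the acyl imidazole 14 give the allyl β-keto ester F5, and methyl propiolate with DABCO gives the quaternary Michael adduct F6.
 - Pd(PPh3)4 with morpholine removes both allyl groups and the β-keto acid loses CO2 to give 20, which is cyclised to 22 by the NaOMe stage of step 11.

2. Step 12. Oxidation at the free ortho position of the ring A phenol, or over-oxidation, may compete with the wanted para-oxidation of ring B.
 Fallback, setting out from 22 and coming back at 23: catalytic aerobic oxidation with Co(salen) (5 mol %) under O2 (1 bar) in DMF at 25 °C. This replaces the stoichiometric radical oxidant by a cobalt–dioxygen path that engages only a phenol with a free para position, so ring A is excluded by mechanism and not by rate. It makes no new compound (none F0).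

3. Step 6. Hydrogenation may be slow, or facial selectivity poor, because the aryl group carries two ortho substituents next to the alkene.
 Fallback, setting out from 6 and coming back at 12: the stereocentre is set by an Evans alkylation instead.
 - NaBH4 in MeOH reduces 6 to the benzyl alcohol F7, and CBr4/PPh3 (Appel reaction) gives the benzyl bromide F8, which is used at once.
 - The sodium enolate (NaN(SiMe3)2, THF, −78 °C) of the known tert-butyl 4-[(4R)-4-benzyl-2-oxo-1,3-oxazolidin-3-yl]-4-oxobutanoate is alkylated with F8 on the face opposite the benzyl group, to give the imide F9.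
 - LiBH4 removes the auxiliary to give the hydroxy tert-butyl ester F10, and PPTS in warm toluene lactonises it to 12.

Further compounds
F1 | step 11 | prop-2-en-1-yl (3R)-3-(hydroxymethyl)-4-[2-methoxy-4,6-bis(methoxymethoxy)-3-prenylphenyl]butanoate | OC[C@@H](CC(=O)OCC=C)Cc1c(OC)c(CC=C(C)C)c(OCOC)cc1OCOC
F2 | step 11 | prop-2-en-1-yl (3R)-4-[2-methoxy-4,6-bis(methoxymethoxy)-3-prenylphenyl]-3-[(methylsulfonyloxy)methyl]butanoate | CS(=O)(=O)OC[C@@H](CC(=O)OCC=C)Cc1c(OC)c(CC=C(C)C)c(OCOC)cc1OCOC
F3 | step 11 | prop-2-en-1-yl (3R)-4-[4,6-dihydroxy-2-methoxy-3-prenylphenyl]-3-[(methylsulfonyloxy)methyl]butanoate | CS(=O)(=O)OC[C@@H](CC(=O)OCC=C)Cc1c(OC)c(CC=C(C)C)c(O)cc1O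
F4 | step 11 | prop-2-en-1-yl 2-[(3R)-5-methoxy-6-prenyl-7-(prop-2-en-1-yloxy)chroman-3-yl]acetate | COc1c(CC=C(C)C)c(OCC=C)cc2c1C[C@H](CC(=O)OCC=C)CO2
F5 | step 11 | prop-2-en-1-yl 2-[(3R)-5-methoxy-6-prenyl-7-(prop-2-en-1-yloxy)chroman-3-yl]-7-methyl-3-oxooct-6-enoate | COc1c(CC=C(C)C)c(OCC=C)cc2c1C[C@H](C(C(=O)OCC=C)C(=O)CCC=C(C)C)CO2
F6 | step 11 | prop-2-en-1-yl 2-[(3R)-5-methoxy-6-prenyl-7-(prop-2-en-1-yloxy)chroman-3-yl]-2-[(1E)-3-methoxy-3-oxoprop-1-en-1-yl]-7-methyl-3-oxooct-6-enoate | COc1c(CC=C(C)C)c(OCC=C)cc2c1C[C@H](C(C(=O)OCC=C)(C(=O)CCC=C(C)C)/C=C/C(=O)OC)CO2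
F0 | step 12 | none | none
F7 | step 6 | [2-methoxy-4,6-bis(methoxymethoxy)-3-prenylphenyl]methanol | OCc1c(OC)c(CC=C(C)C)c(OCOC)cc1OCOC
F8 | step 6 | 2-(bromomethyl)-1-methoxy-3,5-bis(methoxymethoxy)-6-prenylbenzene | BrCc1c(OC)c(CC=C(C)C)c(OCOC)cc1OCOC
F9 | step 6 | tert-butyl (3R)-3-{[(4R)-4-benzyl-2-oxo-1,3-oxazolidin-3-yl]carbonyl}-4-[2-methoxy-4,6-bis(methoxymethoxy)-3-prenylphenyl]butanoate | O=C1OC[C@@H](Cc2ccccc2)N1C(=O)[C@@H](CC(=O)OC(C)(C)C)Cc1c(OC)c(CC=C(C)C)c(OCOC)cc1OCOC
F10 | step 6 | tert-butyl (3R)-3-(hydroxymethyl)-4-[2-methoxy-4,6-bis(methoxymethoxy)-3-prenylphenyl]butanoate | OC[C@@H](CC(=O)OC(C)(C)C)Cc1c(OC)c(CC=C(C)C)c(OCOC)cc1OCOC
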